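**Retrosynthetic overview**
1. Target 28 comes from tris-MOM flavanone 26, and 26 from aldehyde–enol ether 25: ring C is opened at C3–C4, the forward step being an enantioselective intramolecular hydroacylation (the C4 formyl C–H added across C2=C3).
2. Enabling feature: in 25 the enol ether O1–C2(=C3H2) that carries ring B sits ortho to the C4 formyl group on ring A; this alkene is 1,1-disubstituted and has no allylic hydrogen, so hydride can only go to C2 (the one new stereocentre) and the acyl carbon to C3, closing the six-membered ring C.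
3. 25 comes from salicylaldehyde 19 and bromoalkyne 23 (O1–C2 by phenoxide addition to the haloalkyne, then C–Br to C–H).
4. 19 comes from benzylic bromide 5 and glutarate imide 9: an Evans alkylation sets the (R) side-chain centre, Weinreb/Grignard and Wittig steps build the tertiary carbinol and isopropenyl ends, and ortho-formylation of phenol 17 brings in C4.
5. Ring order: rings A and B are bought as benzaldehydes 1 and 20; ring C is the only ring made (step 18); the three MOM ethers leave last.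

Key step: step 18

The route is written for the antipode of DTBM-SEGPHOS that gives the (2S) series; the sense of induction has to be determined on a model aldehyde.

**Route**

Step 1
Reactants: 1 2,4-dihydroxy-6-methoxybenzaldehyde
Product: 2 2-hydroxy-6-methoxy-4-(methoxymethoxy)benzaldehyde
Conditions: MOMCl (1.1 equiv), i-Pr2NEt, CH2Cl2, 0 °C
Reagents that add atoms: chloromethyl methyl ether, COCCl
Why: The 4-OH, para to the formyl group and free of the hydrogen bond that ties the 2-OH to the carbonyl, is the more acidic and accessible phenol, so O-alkylation should occur there only.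

Step 2
Reactants: 2 2-hydroxy-6-methoxy-4-(methoxymethoxy)benzaldehyde
Product: 3 2-formyl-3-methoxy-5-(methoxymethoxy)phenyl 4-methylbenzenesulfonate
Conditions: TsCl, Et3N, DMAP (cat.), CH2Cl2, 0 °C to rt
Reagents that add atoms: 4-methylbenzenesulfonyl chloride, Cc1ccc(cc1)S(=O)(=O)Cl
Why: DMAP-catalysed sulfonylation of the remaining chelated phenol should be clean, and the electron-poor sulfonate both differentiates this oxygen (the later O1) and tempers the electron-rich ring for the benzylic halide stage.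

Step 3
Reactants: 3 2-formyl-3-methoxy-5-(methoxymethoxy)phenyl 4-methylbenzenesulfonate
Product: 4 2-(hydroxymethyl)-3-methoxy-5-(methoxymethoxy)phenyl 4-methylbenzenesulfonate
Conditions: NaBH4, MeOH/THF, 0 °C
Reagents that add atoms: none
Why: Borohydride reduction of the aldehyde should leave the aryl sulfonate and the MOM acetal untouched.

Step 4
Reactants: 4 2-(hydroxymethyl)-3-methoxy-5-(methoxymethoxy)phenyl 4-methylbenzenesulfonate
Product: 5 2-(bromomethyl)-3-methoxy-5-(methoxymethoxy)phenyl 4-methylbenzenesulfonate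
Conditions: CBr4, PPh3, CH2Cl2, 0 °C; crude bromide used at once in step 6
Reagents that add atoms: carbon tetrabromide, BrC(Br)(Br)Br
Why: The Appel reaction converts the benzylic alcohol under near-neutral conditions that should spare the MOM ether, and the ortho sulfonate should make the dialkoxybenzyl bromide stable enough for immediate use.

Step 5
Reactants: 6 (4S)-4-benzyl-1,3-oxazolidin-2-one; 7 methyl 5-chloro-5-oxopentanoate
Product: 9 methyl 5-[(4S)-4-benzyl-2-oxo-1,3-oxazolidin-3-yl]-5-oxopentanoate, via lithium oxazolidinide 8 (not isolated)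
Conditions: n-BuLi, THF, −78 °C; then 7, −78 to 0 °C
Reagents that add atoms: none
Why: N-acylation of the lithiated auxiliary by the acid chloride is the standard entry to Evans imides, and the acid chloride should react far faster than the methyl ester.

Step 6
Reactants: 9 methyl 5-[(4S)-4-benzyl-2-oxo-1,3-oxazolidin-3-yl]-5-oxopentanoate; 5 2-(bromomethyl)-3-methoxy-5-(methoxymethoxy)phenyl 4-methylbenzenesulfonate
Product: 11 methyl (4R)-5-[(4S)-4-benzyl-2-oxo-1,3-oxazolidin-3-yl]-4-{[2-methoxy-4-(methoxymethoxy)-6-(tosyloxy)phenyl]methyl}-5-oxopentanoate, via sodium (Z)-enolate 10 (not isolated)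
Conditions: NaN(SiMe3)2, THF, −78 °C; then 5, −78 to −30 °C
Reagents that add atoms: none
Why: In this Evans asymmetric alkylation the imide α-hydrogen is removed in preference to the ester α-hydrogen, and the chelated (Z)-enolate should be attacked by the benzylic bromide on the face away from the C4 benzyl group of the auxiliary, which sets the (R) side-chain centre.

Step 7
Reactants: 11 methyl (4R)-5-[(4S)-4-benzyl-2-oxo-1,3-oxazolidin-3-yl]-4-{[2-methoxy-4-(methoxymethoxy)-6-(tosyloxy)phenyl]methyl}-5-oxopentanoate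
Product: 13 (2R)-5-methoxy-2-{[2-methoxy-4-(methoxymethoxy)-6-(tosyloxy)phenyl]methyl}-5-oxopentanoic acid, via peroxy acid 12 (not isolated)
Conditions: LiOH, H2O2, THF/H2O, 0 °C; then aq. Na2SO3; then 1 M HCl
Reagents that add atoms: hydrogen peroxide, OO
Why: Hydroperoxide attacks the exocyclic imide carbonyl selectively and is weakly basic, so the auxiliary should be released without epimerisation and with the methyl ester and the aryl sulfonate intact at 0 °C.

Step 8
Reactants: 13 (2R)-5-methoxy-2-{[2-methoxy-4-(methoxymethoxy)-6-(tosyloxy)phenyl]methyl}-5-oxopentanoic acid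
Product: 14 methyl (4R)-5-[methoxy(methyl)amino]-4-{[2-methoxy-4-(methoxymethoxy)-6-(tosyloxy)phenyl]methyl}-5-oxopentanoate
Conditions: MeNHOMe·HCl, EDC·HCl, HOBt (cat.), N-methylmorpholine, CH2Cl2, 0 °C to rt
Reagents that add atoms: N,O-dimethylhydroxylamine hydrochloride, CNOC.Cl
Why: Carbodiimide coupling through the HOBt ester should give the Weinreb amide without touching the α-centre.

Step 9
Reactants: 14 methyl (4R)-5-[methoxy(methyl)amino]-4-{[2-methoxy-4-(methoxymethoxy)-6-(tosyloxy)phenyl]methyl}-5-oxopentanoate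
Product: 15 2-[(2R)-2-acetyl-5-hydroxy-5-methylhexyl]-3-methoxy-5-(methoxymethoxy)phenyl 4-methylbenzenesulfonate
Conditions: MeMgBr (5 equiv), THF, 0 °C; aq. NH4Cl
Reagents that add atoms: methylmagnesium bromide, C[Mg]Br
Why: In this Weinreb ketone synthesis the chelated tetrahedral adduct holds the amide carbon at the ketone level until work-up while the methyl ester takes two methyl groups, so the methyl ketone and the tertiary carbinol should arise in one operation.

Step 10
Reactants: 15 2-[(2R)-2-acetyl-5-hydroxy-5-methylhexyl]-3-methoxy-5-(methoxymethoxy)phenyl 4-methylbenzenesulfonate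
Product: 16 2-[(2R)-5-hydroxy-5-methyl-2-(prop-1-en-2-yl)hexyl]-3-methoxy-5-(methoxymethoxy)phenyl 4-methylbenzenesulfonate
Conditions: Ph3PCH3Br, KOtBu (ylide in excess), THF, 0 °C to rt
Reagents that add atoms: methyltriphenylphosphonium bromide, C[P+](c1ccccc1)(c1ccccc1)c1ccccc1.[Br-]
Why: Wittig methylenation of the methyl ketone should install the isopropenyl group, the tertiary alkoxide being a spectator and the hindered α-methine not expected to enolise at low temperature.

Step 11
Reactants: 16 2-[(2R)-5-hydroxy-5-methyl-2-(prop-1-en-2-yl)hexyl]-3-methoxy-5-(methoxymethoxy)phenyl 4-methylbenzenesulfonate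
Product: 17 2-[(2R)-5-hydroxy-5-methyl-2-(prop-1-en-2-yl)hexyl]-3-methoxy-5-(methoxymethoxy)phenol
Conditions: Mg turnings, MeOH, rt; aq. NH4Cl
Reagents that add atoms: none
Why: Dissolving-metal reductive cleavage of the aryl sulfonate S–O bond should free the phenol without affecting the isolated alkene, the carbinol or the MOM ether.

Step 12
Reactants: 17 2-[(2R)-5-hydroxy-5-methyl-2-(prop-1-en-2-yl)hexyl]-3-methoxy-5-(methoxymethoxy)phenol
Product: 19 2-hydroxy-3-[(2R)-5-hydroxy-5-methyl-2-(prop-1-en-2-yl)hexyl]-4-methoxy-6-(methoxymethoxy)benzaldehyde, via ortho-hydroxymethyl phenol 18 (not isolated)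
Conditions: MgCl2, Et3N, (CH2O)n, MeCN, 80 °C
Reagents that add atoms: paraformaldehyde (formaldehyde), C=O
Why: In the Casnati–Skattebøl formylation the magnesium phenoxide delivers formaldehyde only to the ortho position, and the single free ortho carbon is C4a, so the formyl group should enter between the phenol and the MOM ether and not at the position para to the phenol.

Step 13
Reactants: 20 2,4-dihydroxybenzaldehyde
Product: 21 2,4-bis(methoxymethoxy)benzaldehyde
Conditions: MOMCl (3 equiv), i-Pr2NEt, CH2Cl2, 0 to 40 °C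
Reagents that add atoms: chloromethyl methyl ether, COCCl
Why: With excess reagent and gentle heating both phenols, including the chelated one, should be converted to MOM ethers.

Step 14
Reactants: 21 2,4-bis(methoxymethoxy)benzaldehyde
Product: 22 1-(2,2-dibromoethenyl)-2,4-bis(methoxymethoxy)benzene
Conditions: CBr4, PPh3, Et3N, CH2Cl2, 0 °C
Reagents that add atoms: carbon tetrabromide, BrC(Br)(Br)Br
Why: The first stage of the Corey–Fuchs sequence (Wittig-type dibromomethylenation) is reliable for aryl aldehydes, and the amine buffer should protect the MOM ethers.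

Step 15
Reactants: 22 1-(2,2-dibromoethenyl)-2,4-bis(methoxymethoxy)benzene
Product: 23 1-(bromoethynyl)-2,4-bis(methoxymethoxy)benzene
Conditions: DBU, DMSO, 20 °C
Reagents that add atoms: none
Why: Amidine-mediated E2 loss of HBr from an aryl gem-dibromoalkene should stop at the 1-bromoalkyne.

Step 16
Reactants: 19 2-hydroxy-3-[(2R)-5-hydroxy-5-methyl-2-(prop-1-en-2-yl)hexyl]-4-methoxy-6-(methoxymethoxy)benzaldehyde; 23 1-(bromoethynyl)-2,4-bis(methoxymethoxy)benzene
Product: 24 2-({(Z)-1-[2,4-bis(methoxymethoxy)phenyl]-2-bromoethenyl}oxy)-3-[(2R)-5-hydroxy-5-methyl-2-(prop-1-en-2-yl)hexyl]-4-methoxy-6-(methoxymethoxy)benzaldehyde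
Conditions: K2CO3, DMF, 90 °C
Reagents that add atoms: none
Why: Base-mediated hydrophenoxylation of a 1-bromoalkyne puts the phenoxide on the aryl-bearing carbon (the developing carbanion is stabilised next to bromine) by anti addition, and the rod-shaped electrophile should be reachable even by this di-ortho-substituted phenoxide, which forges the O1–C2 bond.

Step 17
Reactants: 24 2-({(Z)-1-[2,4-bis(methoxymethoxy)phenyl]-2-bromoethenyl}oxy)-3-[(2R)-5-hydroxy-5-methyl-2-(prop-1-en-2-yl)hexyl]-4-methoxy-6-(methoxymethoxy)benzaldehyde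
Product: 25 2-({1-[2,4-bis(methoxymethoxy)phenyl]ethenyl}oxy)-3-[(2R)-5-hydroxy-5-methyl-2-(prop-1-en-2-yl)hexyl]-4-methoxy-6-(methoxymethoxy)benzaldehyde
Conditions: Pd(PPh3)4 (5 mol%), Bu3SnH (1.2 equiv), THF, rt
Reagents that add atoms: none
Why: Oxidative addition of the vinyl C–Br bond to zerovalent palladium, hydride transfer from tin and reductive elimination should give the 1,1-disubstituted enol ether at room temperature without touching the aldehyde or the isopropenyl group.

Step 18
Reactants: 25 2-({1-[2,4-bis(methoxymethoxy)phenyl]ethenyl}oxy)-3-[(2R)-5-hydroxy-5-methyl-2-(prop-1-en-2-yl)hexyl]-4-methoxy-6-(methoxymethoxy)benzaldehyde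
Product: 26 (2S)-2-[2,4-bis(methoxymethoxy)phenyl]-8-[(2R)-5-hydroxy-5-methyl-2-(prop-1-en-2-yl)hexyl]-7-methoxy-5-(methoxymethoxy)-2,3-dihydro-4H-chromen-4-one
Conditions: [Rh(cod)Cl]2 (5 mol%), DTBM-SEGPHOS (10 mol%, enantiomer chosen for the required C2 configuration), NaB[3,5-(CF3)2C6H3]4 (10 mol%), 1,4-dioxane, 70 °C
Reagents that add atoms: none
Why: Proposed new method: oxidative addition of the C4 formyl C–H bond to the cationic monovalent rhodium bisphosphine complex should be followed by insertion of the tethered C2=C3 enol ether into Rh–H, with hydride delivered to C2 and rhodium to C3, and by C–C reductive elimination that forms the C3–C4 bond. The closest known reaction type is the rhodium bisphosphine-catalysed enantioselective endo hydroacylation of ortho-(2-substituted allyl)benzaldehydes to 3-substituted 3,4-dihydronaphthalen-1(2H)-ones and of 2-(1-arylvinyl)benzaldehydes to 3-arylindanones, here moved to an oxygen-tethered 1,1-disubstituted enol ether. Ring C closes in the 6-endo-trig mode with respect to the C2=C3 bond. The new C2 centre is set under catalyst control, the chiral ligand choosing the alkene face at the hydride insertion, while the remote (R) side-chain centre should have no influence. The step needs endo over exo selectivity and chemoselectivity for the enol ether: the exo path would require a tertiary alkyl rhodium at C2 and lead to a quaternary benzofuranone, the enol ether has no allylic hydrogen so no isomerisation can compete, and the side-chain isopropenyl group cannot reach the acyl rhodium centre across the meta relationship. Decarbonylation and β-aryloxy elimination are the competing paths and should be held back by the bulky electron-rich ligand and by O1 being locked inside the forming ring.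

Step 19
Reactants: 26 (2S)-2-[2,4-bis(methoxymethoxy)phenyl]-8-[(2R)-5-hydroxy-5-methyl-2-(prop-1-en-2-yl)hexyl]-7-methoxy-5-(methoxymethoxy)-2,3-dihydro-4H-chromen-4-one
Product: 28 (2S)-2-(2,4-dihydroxyphenyl)-5-hydroxy-8-[(2R)-5-hydroxy-5-methyl-2-(prop-1-en-2-yl)hexyl]-7-methoxy-2,3-dihydro-4H-chromen-4-one, via tetrakis(trimethylsilyl) ether 27 (not isolated)
Conditions: TMSOTf, 2,2′-bipyridyl, MeCN, 0 °C to rt; then H2O/THF, aq. citric acid, rt
Reagents that add atoms: none
Why: Silyl triflate with bipyridyl exchanges aryl MOM acetals for silyl ethers under non-acidic conditions and mild aqueous work-up cleaves all Si–O bonds, which should avoid the protic acid or base that would ionise the C2–O1 bond, open ring C or dehydrate the tertiary carbinol.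

**Compound list**
1 | 2,4-dihydroxy-6-methoxybenzaldehyde | O=Cc1c(O)cc(O)cc1OC | starting material
2 | 2-hydroxy-6-methoxy-4-(methoxymethoxy)benzaldehyde | O=Cc1c(O)cc(OCOC)cc1OC | intermediate
3 | 2-formyl-3-methoxy-5-(methoxymethoxy)phenyl 4-methylbenzenesulfonate | O=Cc1c(OS(=O)(=O)c2ccc(C)cc2)cc(OCOC)cc1OC | intermediate
4 | 2-(hydroxymethyl)-3-methoxy-5-(methoxymethoxy)phenyl 4-methylbenzenesulfonate | OCc1c(OS(=O)(=O)c2ccc(C)cc2)cc(OCOC)cc1OC | intermediate
5 | 2-(bromomethyl)-3-methoxy-5-(methoxymethoxy)phenyl 4-methylbenzenesulfonate | BrCc1c(OS(=O)(=O)c2ccc(C)cc2)cc(OCOC)cc1OC | intermediate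
6 | (4S)-4-benzyl-1,3-oxazolidin-2-one | O=C1N[C@@H](Cc2ccccc2)CO1 | starting material
7 | methyl 5-chloro-5-oxopentanoate | COC(=O)CCCC(Cl)=O | starting material
8 | lithium (4S)-4-benzyl-2-oxo-1,3-oxazolidin-3-ide | [Li+].O=C1[N-][C@@H](Cc2ccccc2)CO1 | intermediate
9 | methyl 5-[(4S)-4-benzyl-2-oxo-1,3-oxazolidin-3-yl]-5-oxopentanoate | COC(=O)CCCC(=O)N1[C@@H](Cc2ccccc2)COC1=O | intermediate
10 | sodium (1Z)-1-[(4S)-4-benzyl-2-oxo-1,3-oxazolidin-3-yl]-5-methoxy-5-oxopent-1-en-1-olate | [Na+].COC(=O)CC/C=C(\[O-])N1[C@@H](Cc2ccccc2)COC1=O | intermediate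
11 | methyl (4R)-5-[(4S)-4-benzyl-2-oxo-1,3-oxazolidin-3-yl]-4-{[2-methoxy-4-(methoxymethoxy)-6-(tosyloxy)phenyl]methyl}-5-oxopentanoate | COC(=O)CC[C@H](Cc1c(OC)cc(OCOC)cc1OS(=O)(=O)c1ccc(C)cc1)C(=O)N1[C@@H](Cc2ccccc2)COC1=O | intermediate
12 | (2R)-5-methoxy-2-{[2-methoxy-4-(methoxymethoxy)-6-(tosyloxy)phenyl]methyl}-5-oxopentaneperoxoic acid | COC(=O)CC[C@H](Cc1c(OC)cc(OCOC)cc1OS(=O)(=O)c1ccc(C)cc1)C(=O)OO | intermediate
13 | (2R)-5-methoxy-2-{[2-methoxy-4-(methoxymethoxy)-6-(tosyloxy)phenyl]methyl}-5-oxopentanoic acid | COC(=O)CC[C@H](Cc1c(OC)cc(OCOC)cc1OS(=O)(=O)c1ccc(C)cc1)C(=O)O | intermediate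
14 | methyl (4R)-5-[methoxy(methyl)amino]-4-{[2-methoxy-4-(methoxymethoxy)-6-(tosyloxy)phenyl]methyl}-5-oxopentanoate | COC(=O)CC[C@H](Cc1c(OC)cc(OCOC)cc1OS(=O)(=O)c1ccc(C)cc1)C(=O)N(C)OC | intermediate
15 | 2-[(2R)-2-acetyl-5-hydroxy-5-methylhexyl]-3-methoxy-5-(methoxymethoxy)phenyl 4-methylbenzenesulfonate | CC(C)(O)CC[C@H](Cc1c(OC)cc(OCOC)cc1OS(=O)(=O)c1ccc(C)cc1)C(C)=O | intermediate
16 | 2-[(2R)-5-hydroxy-5-methyl-2-(prop-1-en-2-yl)hexyl]-3-methoxy-5-(methoxymethoxy)phenyl 4-methylbenzenesulfonate | CC(C)(O)CC[C@H](Cc1c(OC)cc(OCOC)cc1OS(=O)(=O)c1ccc(C)cc1)C(C)=C | intermediate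
17 | 2-[(2R)-5-hydroxy-5-methyl-2-(prop-1-en-2-yl)hexyl]-3-methoxy-5-(methoxymethoxy)phenol | CC(C)(O)CC[C@H](Cc1c(OC)cc(OCOC)cc1O)C(C)=C | intermediate
18 | 2-(hydroxymethyl)-6-[(2R)-5-hydroxy-5-methyl-2-(prop-1-en-2-yl)hexyl]-5-methoxy-3-(methoxymethoxy)phenol | CC(C)(O)CC[C@H](Cc1c(OC)cc(OCOC)c(CO)c1O)C(C)=C | intermediate
19 | 2-hydroxy-3-[(2R)-5-hydroxy-5-methyl-2-(prop-1-en-2-yl)hexyl]-4-methoxy-6-(methoxymethoxy)benzaldehyde | CC(C)(O)CC[C@H](Cc1c(OC)cc(OCOC)c(C=O)c1O)C(C)=C | intermediate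
20 | 2,4-dihydroxybenzaldehyde | O=Cc1ccc(O)cc1O | starting material
21 | 2,4-bis(methoxymethoxy)benzaldehyde | O=Cc1ccc(OCOC)cc1OCOC | intermediate
22 | 1-(2,2-dibromoethenyl)-2,4-bis(methoxymethoxy)benzene | BrC(Br)=Cc1ccc(OCOC)cc1OCOC | intermediate
23 | 1-(bromoethynyl)-2,4-bis(methoxymethoxy)benzene | BrC#Cc1ccc(OCOC)cc1OCOC | intermediate
24 | 2-({(Z)-1-[2,4-bis(methoxymethoxy)phenyl]-2-bromoethenyl}oxy)-3-[(2R)-5-hydroxy-5-methyl-2-(prop-1-en-2-yl)hexyl]-4-methoxy-6-(methoxymethoxy)benzaldehyde | CC(C)(O)CC[C@H](Cc1c(OC)cc(OCOC)c(C=O)c1O/C(=C\Br)c1ccc(OCOC)cc1OCOC)C(C)=C | intermediate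
25 | 2-({1-[2,4-bis(methoxymethoxy)phenyl]ethenyl}oxy)-3-[(2R)-5-hydroxy-5-methyl-2-(prop-1-en-2-yl)hexyl]-4-methoxy-6-(methoxymethoxy)benzaldehyde | CC(C)(O)CC[C@H](Cc1c(OC)cc(OCOC)c(C=O)c1OC(=C)c1ccc(OCOC)cc1OCOC)C(C)=C | intermediate
26 | (2S)-2-[2,4-bis(methoxymethoxy)phenyl]-8-[(2R)-5-hydroxy-5-methyl-2-(prop-1-en-2-yl)hexyl]-7-methoxy-5-(methoxymethoxy)-2,3-dihydro-4H-chromen-4-one | C=C(C)[C@H](CCC(C)(C)O)Cc1c(OC)cc(OCOC)c2c1O[C@H](c1ccc(OCOC)cc1OCOC)CC2=O | intermediate
27 | (2S)-2-[2,4-bis(trimethylsilyloxy)phenyl]-7-methoxy-8-[(2R)-5-methyl-2-(prop-1-en-2-yl)-5-(trimethylsilyloxy)hexyl]-5-(trimethylsilyloxy)-2,3-dihydro-4H-chromen-4-one | C=C(C)[C@H](CCC(C)(C)O[Si](C)(C)C)Cc1c(OC)cc(O[Si](C)(C)C)c2c1O[C@H](c1ccc(O[Si](C)(C)C)cc1O[Si](C)(C)C)CC2=O | intermediate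
28 | (2S)-2-(2,4-dihydroxyphenyl)-5-hydroxy-8-[(2R)-5-hydroxy-5-methyl-2-(prop-1-en-2-yl)hexyl]-7-methoxy-2,3-dihydro-4H-chromen-4-one | C=C(C)[C@H](CCC(C)(C)O)Cc1c(OC)cc(O)c2c1O[C@H](c1ccc(O)cc1O)CC2=O | target

**Step count and risks**

Total step count: 19. Longest linear sequence: 15 steps (steps 1 to 4, 6 to 12 and 16 to 19).

The three steps most likely to fail:

Step 18 (proposed new method). The acyl rhodium hydride may lose CO before the alkene inserts, insertion may take the exo sense, the alkyl rhodium intermediate may expel the aryloxide, or the facial selectivity at C2 may be poor. The fallback is the classical chalcone route; it sets out from 19 and comes back to the route at 26. Addition of MeMgBr (excess, THF, 0 °C) to the formyl group should give the benzylic carbinol F1 as both carbinol epimers, and MnO2 (CH2Cl2, rt) the 2′-hydroxyacetophenone F2. Claisen–Schmidt condensation of F2 with aldehyde 21 (KOH, EtOH, rt) should give the (E)-chalcone F3, in which only the future O1 is a free phenol. Intramolecular oxa-Michael addition (NaOAc, EtOH, reflux) should then give 26 together with its (2R) epimer F4, and 26 is taken from this pair by preparative chromatography on a chiral stationary phase.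

Step 16. The chelated, di-ortho-substituted phenoxide may add too slowly, so that halophilic attack on the bromoalkyne and ring bromination of the electron-rich phenoxide take over. The fallback builds the enol ether by ester methylenation; it sets out from 19 (with aldehyde 21), comes back at 25 and bypasses steps 16 and 17. Pinnick oxidation of 21 (NaClO2, NaH2PO4, 2-methylbut-2-ene, t-BuOH/H2O) should give 2,4-bis(methoxymethoxy)benzoic acid F5, and acylation of the phenol of 19 (EDC·HCl, DMAP, CH2Cl2) the aryl ester F6. The formyl group is masked as the dimethyl acetal F7 (HC(OMe)3, PPTS cat., MeOH, rt), and Tebbe olefination of the ester carbonyl (Cp2Ti(μ-Cl)(μ-CH2)AlMe2, pyridine, THF/toluene, −40 °C to rt) should give the enol ether acetal F8. The very labile 2,6-dioxygenated benzaldehyde acetal is then hydrolysed (PPTS cat., acetone/H2O, 0 °C) to 25 before the aryl enol ether reacts.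

Step 6. The electron-rich benzylic bromide 5 may ionise and alkylate its own ring before it meets the enolate. The fallback forms the same C–C bond from the stable aldehyde; it sets out from 3 (with acid chloride 7) and comes back at 13. The purchased (4R) antipode of auxiliary 6 is N-acylated with 7 (n-BuLi, THF, −78 °C) to the imide F9. Evans syn aldol addition of its dibutylboron enolate to 3 (Bu2BOTf, i-Pr2NEt, CH2Cl2, −78 to 0 °C; H2O2, pH 7 buffer) should give the aldol F10; the antipodal auxiliary is needed because the boron enolate reacts on the face opposite to that used by the chelated sodium enolate. The benzylic hydroxyl is converted to the thiocarbonyl imidazolide F11 (1,1′-thiocarbonyldiimidazole, DMAP, THF) and removed by Barton–McCombie deoxygenation (Bu3SnH, AIBN, toluene, 90 °C) to the imide F12, which is cleaved with LiOH/H2O2 as in step 7 to 13.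

**Further compounds**
F1 | step 18 | 2-(1-hydroxyethyl)-6-[(2R)-5-hydroxy-5-methyl-2-(prop-1-en-2-yl)hexyl]-5-methoxy-3-(methoxymethoxy)phenol (both carbinol epimers) | CC(C)(O)CC[C@H](Cc1c(OC)cc(OCOC)c(C(C)O)c1O)C(C)=C
F2 | step 18 | 1-{2-hydroxy-3-[(2R)-5-hydroxy-5-methyl-2-(prop-1-en-2-yl)hexyl]-4-methoxy-6-(methoxymethoxy)phenyl}ethan-1-one | CC(C)(O)CC[C@H](Cc1c(OC)cc(OCOC)c(C(C)=O)c1O)C(C)=C
F3 | step 18 | (2E)-3-[2,4-bis(methoxymethoxy)phenyl]-1-{2-hydroxy-3-[(2R)-5-hydroxy-5-methyl-2-(prop-1-en-2-yl)hexyl]-4-methoxy-6-(methoxymethoxy)phenyl}prop-2-en-1-one | CC(C)(O)CC[C@H](Cc1c(OC)cc(OCOC)c(C(=O)/C=C/c2ccc(OCOC)cc2OCOC)c1O)C(C)=C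
F4 | step 18 | (2R)-2-[2,4-bis(methoxymethoxy)phenyl]-8-[(2R)-5-hydroxy-5-methyl-2-(prop-1-en-2-yl)hexyl]-7-methoxy-5-(methoxymethoxy)-2,3-dihydro-4H-chromen-4-one | C=C(C)[C@H](CCC(C)(C)O)Cc1c(OC)cc(OCOC)c2c1O[C@@H](c1ccc(OCOC)cc1OCOC)CC2=O
F5 | step 16 | 2,4-bis(methoxymethoxy)benzoic acid | OC(=O)c1ccc(OCOC)cc1OCOC
F6 | step 16 | 2-formyl-6-[(2R)-5-hydroxy-5-methyl-2-(prop-1-en-2-yl)hexyl]-5-methoxy-3-(methoxymethoxy)phenyl 2,4-bis(methoxymethoxy)benzoate | CC(C)(O)CC[C@H](Cc1c(OC)cc(OCOC)c(C=O)c1OC(=O)c1ccc(OCOC)cc1OCOC)C(C)=C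
F7 | step 16 | 2-(dimethoxymethyl)-6-[(2R)-5-hydroxy-5-methyl-2-(prop-1-en-2-yl)hexyl]-5-methoxy-3-(methoxymethoxy)phenyl 2,4-bis(methoxymethoxy)benzoate | CC(C)(O)CC[C@H](Cc1c(OC)cc(OCOC)c(C(OC)OC)c1OC(=O)c1ccc(OCOC)cc1OCOC)C(C)=C
F8 | step 16 | (5R)-5-{[2-({1-[2,4-bis(methoxymethoxy)phenyl]ethenyl}oxy)-3-(dimethoxymethyl)-6-methoxy-4-(methoxymethoxy)phenyl]methyl}-2,6-dimethylhept-6-en-2-ol | CC(C)(O)CC[C@H](Cc1c(OC)cc(OCOC)c(C(OC)OC)c1OC(=C)c1ccc(OCOC)cc1OCOC)C(C)=C
F9 | step 6 | methyl 5-[(4R)-4-benzyl-2-oxo-1,3-oxazolidin-3-yl]-5-oxopentanoate | COC(=O)CCCC(=O)N1[C@H](Cc2ccccc2)COC1=O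
F10 | step 6 | methyl (4R)-5-[(4R)-4-benzyl-2-oxo-1,3-oxazolidin-3-yl]-4-{(R)-hydroxy[2-methoxy-4-(methoxymethoxy)-6-(tosyloxy)phenyl]methyl}-5-oxopentanoate | COC(=O)CC[C@H]([C@@H](O)c1c(OC)cc(OCOC)cc1OS(=O)(=O)c1ccc(C)cc1)C(=O)N1[C@H](Cc2ccccc2)COC1=O
F11 | step 6 | methyl (4R)-5-[(4R)-4-benzyl-2-oxo-1,3-oxazolidin-3-yl]-4-{(R)-[(1H-imidazol-1-ylcarbonothioyl)oxy][2-methoxy-4-(methoxymethoxy)-6-(tosyloxy)phenyl]methyl}-5-oxopentanoate | COC(=O)CC[C@H]([C@@H](OC(=S)n1ccnc1)c1c(OC)cc(OCOC)cc1OS(=O)(=O)c1ccc(C)cc1)C(=O)N1[C@H](Cc2ccccc2)COC1=O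
F12 | step 6 | methyl (4R)-5-[(4R)-4-benzyl-2-oxo-1,3-oxazolidin-3-yl]-4-{[2-methoxy-4-(methoxymethoxy)-6-(tosyloxy)phenyl]methyl}-5-oxopentanoate | COC(=O)CC[C@H](Cc1c(OC)cc(OCOC)cc1OS(=O)(=O)c1ccc(C)cc1)C(=O)N1[C@H](Cc2ccccc2)COC1=O
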